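**Retrosynthetic overview**
1. Rings: A azepane, B 2-pyrroline (enamine), C oxolane, D spiro hydroxy lactone, E pendant lactone; they are formed in the order C, D, E, A, B.
2. Ring B last: its C–N bond by 5-endo-dig hydroamination of the ring A N–H onto an alkyne (the new step); ring A just before it by N-alkylation with a chloropropyl chain.
3. Ring E: acyl Sonogashira coupling of a terminal alkyne with an Evans-derived acid chloride, asymmetric transfer hydrogenation, lactonization; the aminomethine centre by Ellman sulfinimine propargylation of an aldehyde made from a vinyl group.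
4. Ring D: ring C lactone → exocyclic enol ether → alpha-ketal aldehyde → Evans syn-aldol → acid spiroketal-lactonization.
5. Ring C first: (R)-butenolide from (R)-1,2-epoxy-5-hexene; vinyl cuprate addition and enolate ethylation set its other two centres.

Assumption: metal enolates, organometallic species and other charged reactive intermediates are not numbered, neutral intermediates carried on without isolation are numbered, small reagents that donate atoms are listed as reagents and not numbered; Sp = (3R,4R,5R,7R,8R,9S)-7-(3-chloropropyl)-9-ethyl-4-hydroxy-3-methyl-2-oxo-1,6-dioxaspiro[4.4]nonan-8-yl.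

**Route**

Step 1
Reactants: 1 (R)-2-(but-3-en-1-yl)oxirane
Product: 3 (5R)-5-(but-3-en-1-yl)-3-(phenylsulfanyl)oxolan-2-one, via hydroxy acid 2 (not isolated)
Conditions: PhSCH2CO2H, LDA (2.2 equiv), THF, 0 °C; then 1, 0 °C → rt; 1 M HCl; TsOH·H2O (cat.), toluene, 80 °C
Reagents that add atoms: (phenylsulfanyl)acetic acid (OC(=O)CSc1ccccc1)
Why: The acid dianion opens the terminal epoxide at CH2 by SN2, leaving the stereocentre untouched, and acid closes the gamma-lactone (epoxide opening–lactonization).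

Step 2
Reactants: 3 (5R)-5-(but-3-en-1-yl)-3-(phenylsulfanyl)oxolan-2-one
Product: 5 (5R)-5-(but-3-en-1-yl)furan-2(5H)-one, via sulfoxide 4 (not isolated)
Conditions: mCPBA (1.0 equiv), CH2Cl2, −78 °C; then CaCO3, toluene, 110 °C
Reagents that add atoms: none
Why: Sulfide oxidation followed by thermal syn-elimination of the sulfoxide can only form the ring double bond, giving the butenolide (sulfoxide elimination).

Step 3
Reactants: 5 (5R)-5-(but-3-en-1-yl)furan-2(5H)-one
Product: 7 (5R)-5-(3-hydroxypropyl)furan-2(5H)-one, via aldehyde 6 (not isolated)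
Conditions: O3, CH2Cl2, −78 °C; PPh3, −78 °C → rt; then NaBH(OAc)3, AcOH, rt
Reagents that add atoms: ozone ([O-][O+]=O)
Why: The terminal alkene is ozonized far faster than the electron-poor butenolide, and the mild borohydride reduces only the aldehyde (ozonolysis with reductive work-up).

Step 4
Reactants: 7 (5R)-5-(3-hydroxypropyl)furan-2(5H)-one
Product: 8 (5R)-5-(3-chloropropyl)furan-2(5H)-one
Conditions: N-chlorosuccinimide, PPh3, CH2Cl2, 0 °C → rt
Reagents that add atoms: N-chlorosuccinimide (ClN1C(=O)CCC1=O)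
Why: Appel-type chlorination of the primary alcohol through the alkoxyphosphonium ion gives a chloride that is inert until ring A closure.

Step 5
Reactants: 8 (5R)-5-(3-chloropropyl)furan-2(5H)-one
Product: 9 (3S,4S,5R)-5-(3-chloropropyl)-4-ethenyl-3-ethyloxolan-2-one
Conditions: CH2=CHMgBr (2.2 equiv), CuBr·SMe2 (1.1 equiv), THF, −78 °C; then EtI (5 equiv), DMPU, −78 → −20 °C
Reagents that add atoms: vinylmagnesium bromide (C=C[Mg]Br); ethyl iodide (CCI)
Why: The vinyl cuprate adds anti to the existing side chain and the enolate is ethylated anti to the new vinyl group, so the all-trans lactone results (tandem conjugate addition–enolate alkylation).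

Step 6
Reactants: 9 (3S,4S,5R)-5-(3-chloropropyl)-4-ethenyl-3-ethyloxolan-2-one
Product: 10 (2R,3S,4S)-2-(3-chloropropyl)-3-ethenyl-4-ethyl-5-methylideneoxolane
Conditions: Cp2TiMe2 (3 equiv), toluene, 70 °C, dark
Reagents that add atoms: dimethyltitanocene (C[Ti](C)(C1C=CC=C1)C1C=CC=C1)
Why: Petasis methylenation turns the lactone carbonyl into the exocyclic enol ether under non-acidic conditions that leave the three stereocentres alone.

Step 7
Reactants: 10 (2R,3S,4S)-2-(3-chloropropyl)-3-ethenyl-4-ethyl-5-methylideneoxolane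
Product: 12 [(3S,4S,5R)-5-(3-chloropropyl)-4-ethenyl-3-ethyl-2-methoxyoxolan-2-yl]methanol, via spiro-epoxide 11 (not isolated)
Conditions: DMDO (1.1 equiv, acetone), CH2Cl2, −78 → −40 °C; then MeOH, PPTS (cat.), −40 → 0 °C
Reagents that add atoms: dimethyldioxirane (CC1(C)OO1); methanol (CO)
Why: The electron-rich enol ether is epoxidized in preference to the vinyl group and methanol opens the epoxide at the anomeric carbon through the oxocarbenium ion (enol ether epoxidation–solvolysis); the anomeric mixture is harmless because this carbon is re-equilibrated in step 10.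

Step 8
Reactants: 12 [(3S,4S,5R)-5-(3-chloropropyl)-4-ethenyl-3-ethyl-2-methoxyoxolan-2-yl]methanol
Product: 13 (3S,4S,5R)-5-(3-chloropropyl)-4-ethenyl-3-ethyl-2-methoxyoxolane-2-carbaldehyde
Conditions: Dess–Martin periodinane, pyridine, CH2Cl2, 0 °C → rt
Reagents that add atoms: none
Why: Dess–Martin oxidation of the primary alcohol gives a non-enolizable alpha-ketal aldehyde under buffered conditions that keep the ketal.

Step 9
Reactants: 13 (3S,4S,5R)-5-(3-chloropropyl)-4-ethenyl-3-ethyl-2-methoxyoxolane-2-carbaldehyde; 14 (4R)-4-benzyl-3-propanoyl-1,3-oxazolidin-2-one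
Product: 15 (4R)-4-benzyl-3-{(2R,3R)-3-[(3S,4S,5R)-5-(3-chloropropyl)-4-ethenyl-3-ethyl-2-methoxyoxolan-2-yl]-3-hydroxy-2-methylpropanoyl}-1,3-oxazolidin-2-one
Conditions: 14, Bu2BOTf, i-Pr2NEt, CH2Cl2, 0 °C; then 13, −78 → 0 °C; pH 7 buffer, MeOH, 30% H2O2, 0 °C
Reagents that add atoms: none
Why: Evans syn-aldol: the Z boron enolate reacts through a Zimmerman–Traxler chair under auxiliary control, setting the methyl- and hydroxy-bearing carbons of the future ring D as R and R.

Step 10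
Reactants: 15 (4R)-4-benzyl-3-{(2R,3R)-3-[(3S,4S,5R)-5-(3-chloropropyl)-4-ethenyl-3-ethyl-2-methoxyoxolan-2-yl]-3-hydroxy-2-methylpropanoyl}-1,3-oxazolidin-2-one
Product: 17 (3R,4R,5R,7R,8S,9S)-7-(3-chloropropyl)-8-ethenyl-9-ethyl-4-hydroxy-3-methyl-1,6-dioxaspiro[4.4]nonan-2-one, via carboxylic acid 16 (not isolated)
Conditions: LiOH, 30% H2O2, THF/H2O, 0 °C; Na2SO3; 1 M HCl (pH 3); then CSA (0.1 equiv), 4 Å MS, CH2Cl2, rt
Reagents that add atoms: hydrogen peroxide (OO)
Why: Hydroperoxide cleaves the auxiliary, then acid ionizes the methyl ketal and the carboxylic acid traps the oxocarbenium ion, the spiro centre equilibrating to the R isomer in which the ring D carbon lies trans to the neighbouring ethyl group (thermodynamic spiroketal-lactonization).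

Step 11
Reactants: 17 (3R,4R,5R,7R,8S,9S)-7-(3-chloropropyl)-8-ethenyl-9-ethyl-4-hydroxy-3-methyl-1,6-dioxaspiro[4.4]nonan-2-one
Product: 18 (3R,4R,5R,7R,8S,9S)-7-(3-chloropropyl)-9-ethyl-4-hydroxy-3-methyl-2-oxo-1,6-dioxaspiro[4.4]nonane-8-carbaldehyde
Conditions: O3, CH2Cl2/MeOH, −78 °C; then Me2S, −78 °C → rt
Reagents that add atoms: ozone ([O-][O+]=O)
Why: Ozonolysis of the only remaining alkene gives the aldehyde, whose alpha centre already has the stable all-trans arrangement.

Step 12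
Reactants: 18 (3R,4R,5R,7R,8S,9S)-7-(3-chloropropyl)-9-ethyl-4-hydroxy-3-methyl-2-oxo-1,6-dioxaspiro[4.4]nonane-8-carbaldehyde
Product: 19 (R)-N-[(E)-Sp-methylidene]-2-methylpropane-2-sulfinamide
Conditions: (R)-t-BuS(O)NH2, CuSO4 (anhydrous), PPTS (cat.), CH2Cl2, rt
Reagents that add atoms: (R)-2-methylpropane-2-sulfinamide (CC(C)(C)[S@@](=O)N)
Why: Ellman condensation gives the E N-sulfinyl aldimine under mild dehydrating conditions that leave the lactone and the free hydroxyl alone.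

Step 13
Reactants: 19 (R)-N-[(E)-Sp-methylidene]-2-methylpropane-2-sulfinamide
Product: 20 (R)-N-[(1S)-1-Sp-but-3-yn-1-yl]-2-methylpropane-2-sulfinamide
Conditions: propargyl bromide, In powder, THF, 60 °C
Reagents that add atoms: propargyl bromide (BrCC#C)
Why: Barbier propargylation of the Ellman imine: allenylindium adds through a chelated six-membered transition state to the Si face of the (R)-sulfinyl imine, setting the aminomethine carbon as S, and indium tolerates the hydroxyl, lactone and alkyl chloride.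

Step 14
Reactants: 14 (4R)-4-benzyl-3-propanoyl-1,3-oxazolidin-2-one
Product: 21 tert-butyl (3S)-4-[(4R)-4-benzyl-2-oxo-1,3-oxazolidin-3-yl]-3-methyl-4-oxobutanoate
Conditions: NaHMDS, THF, −78 °C; then BrCH2CO2t-Bu, −78 → −40 °C
Reagents that add atoms: tert-butyl bromoacetate (CC(C)(C)OC(=O)CBr)
Why: Evans alkylation: the chelated Z sodium enolate is alkylated on the face away from the benzyl group, giving the S methyl-bearing centre of ring E.

Step 15
Reactants: 21 tert-butyl (3S)-4-[(4R)-4-benzyl-2-oxo-1,3-oxazolidin-3-yl]-3-methyl-4-oxobutanoate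
Product: 22 (3S)-4-[(4R)-4-benzyl-2-oxo-1,3-oxazolidin-3-yl]-3-methyl-4-oxobutanoic acid
Conditions: TFA, CH2Cl2, 0 °C → rt
Reagents that add atoms: none
Why: Acidolysis of the tert-butyl ester through the tert-butyl cation frees the acid without touching the imide or the stereocentre.

Step 16
Reactants: 20 (R)-N-[(1S)-1-Sp-but-3-yn-1-yl]-2-methylpropane-2-sulfinamide; 22 (3S)-4-[(4R)-4-benzyl-2-oxo-1,3-oxazolidin-3-yl]-3-methyl-4-oxobutanoic acid
Product: 24 (R)-N-[(1S,7S)-8-[(4R)-4-benzyl-2-oxo-1,3-oxazolidin-3-yl]-7-methyl-5,8-dioxo-1-Sp-oct-3-yn-1-yl]-2-methylpropane-2-sulfinamide, via acid chloride 23 (not isolated)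
Conditions: 22, (COCl)2, DMF (cat.), CH2Cl2, 0 °C → rt, evaporate; then 20, PdCl2(PPh3)2 (3 mol%), copper iodide CuI (6 mol%), Et3N, THF, rt
Reagents that add atoms: none
Why: Acyl Sonogashira coupling joins the terminal alkyne to the fresh acid chloride faster than the hindered secondary hydroxyl or the sulfinamide N–H can be acylated, giving the ynone.

Step 17
Reactants: 24 (R)-N-[(1S,7S)-8-[(4R)-4-benzyl-2-oxo-1,3-oxazolidin-3-yl]-7-methyl-5,8-dioxo-1-Sp-oct-3-yn-1-yl]-2-methylpropane-2-sulfinamide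
Product: 26 (R)-N-{(1S)-4-[(2S,4S)-4-methyl-5-oxooxolan-2-yl]-1-Sp-but-3-yn-1-yl}-2-methylpropane-2-sulfinamide, via propargylic alcohol 25 (not isolated)
Conditions: Ru(p-cymene)[(S,S)-TsNCH(Ph)CH(Ph)NH] (2 mol%), i-PrOH, rt; then DBU (0.2 equiv), CH2Cl2, rt
Reagents that add atoms: none
Why: Noyori asymmetric transfer hydrogenation with the (S,S) catalyst, the alkynyl group acting as the pi-substituent, gives the S carbinol, which lactonizes onto the acyl oxazolidinone to the cis-disubstituted ring E.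

Step 18
Reactants: 26 (R)-N-{(1S)-4-[(2S,4S)-4-methyl-5-oxooxolan-2-yl]-1-Sp-but-3-yn-1-yl}-2-methylpropane-2-sulfinamide
Product: 28 azepane secondary amine (ring A closed; N–H; 3-[(2S,4S)-4-methyl-5-oxooxolan-2-yl]prop-2-yn-1-yl on the S aminomethine carbon), via primary amine 27 (not isolated)
Conditions: HCl (4 M in dioxane), CH2Cl2, 0 °C → rt, evaporate; then K2CO3, NaI (0.3 equiv), MeCN (0.01 M), 70 °C
Reagents that add atoms: none
Why: HCl removes the sulfinyl group and the freed amine displaces the primary chloride (iodide-assisted 7-exo-tet SN2 at high dilution) to close ring A with no stereocentre involved.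

Step 19
Reactants: 28 azepane secondary amine (ring A closed; N–H; 3-[(2S,4S)-4-methyl-5-oxooxolan-2-yl]prop-2-yn-1-yl on the S aminomethine carbon)
Product: 29 CNP0272443.1
Conditions: [(IPr)Au(NCMe)]SbF6 (5 mol%; IPr = 1,3-bis(2,6-diisopropylphenyl)imidazol-2-ylidene), 2,6-di-tert-butylpyridine (10 mol%), toluene, 60 °C, argon
Reagents that add atoms: none
Why: Proposed new method: the cationic gold complex activates the internal alkyne and the free secondary ring A nitrogen attacks the distal alkyne carbon anti to gold in the only geometrically possible 5-endo-dig mode, the hindered pyridine shuttling the ammonium proton to protodeaurate the vinylgold and release the bridgehead-nitrogen enamine with no stereocentre changed; the lactone oxygen is not beta to gold and the ring-locked ester cannot undergo acyloxy migration, so the propargylic C–O bond should survive; the closest known reaction type is the gold-, silver- or palladium-catalysed 5-endo-dig hydroamination of N-protected or primary homopropargylic amines to 2-pyrrolines and 1-pyrrolines, which to my knowledge has not been shown for an unprotected secondary cyclic amine adding to an alkyne that carries a propargylic lactone.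

**Compound list**
1 | (R)-2-(but-3-en-1-yl)oxirane [(R)-1,2-epoxy-5-hexene] | C=CCC[C@@H]1CO1 | starting material
2 | (4R)-4-hydroxy-2-(phenylsulfanyl)oct-7-enoic acid (C2 epimers) | OC(=O)C(Sc1ccccc1)C[C@H](O)CCC=C | intermediate
3 | (5R)-5-(but-3-en-1-yl)-3-(phenylsulfanyl)oxolan-2-one (C3 epimers) | O=C1O[C@H](CCC=C)CC1Sc1ccccc1 | intermediate
4 | (5R)-5-(but-3-en-1-yl)-3-(phenylsulfinyl)oxolan-2-one | O=C1O[C@H](CCC=C)CC1S(=O)c1ccccc1 | intermediate
5 | (5R)-5-(but-3-en-1-yl)furan-2(5H)-one | O=C1O[C@H](CCC=C)C=C1 | intermediate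
6 | 3-[(2R)-5-oxo-2,5-dihydrofuran-2-yl]propanal | O=C1O[C@H](CCC=O)C=C1 | intermediate
7 | (5R)-5-(3-hydroxypropyl)furan-2(5H)-one | O=C1O[C@H](CCCO)C=C1 | intermediate
8 | (5R)-5-(3-chloropropyl)furan-2(5H)-one | O=C1O[C@H](CCCCl)C=C1 | intermediate
9 | (3S,4S,5R)-5-(3-chloropropyl)-4-ethenyl-3-ethyloxolan-2-one | CC[C@H]1[C@H](C=C)[C@@H](CCCCl)OC1=O | intermediate
10 | (2R,3S,4S)-2-(3-chloropropyl)-3-ethenyl-4-ethyl-5-methylideneoxolane | CC[C@H]1[C@H](C=C)[C@@H](CCCCl)OC1=C | intermediate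
11 | (5R,6S,7S)-5-(3-chloropropyl)-6-ethenyl-7-ethyl-1,4-dioxaspiro[2.4]heptane (spiro epimers) | CC[C@H]1[C@H](C=C)[C@@H](CCCCl)OC12CO2 | intermediate
12 | [(3S,4S,5R)-5-(3-chloropropyl)-4-ethenyl-3-ethyl-2-methoxyoxolan-2-yl]methanol (C2 anomers) | CC[C@H]1[C@H](C=C)[C@@H](CCCCl)OC1(CO)OC | intermediate
13 | (3S,4S,5R)-5-(3-chloropropyl)-4-ethenyl-3-ethyl-2-methoxyoxolane-2-carbaldehyde (C2 anomers) | CC[C@H]1[C@H](C=C)[C@@H](CCCCl)OC1(C=O)OC | intermediate
14 | (4R)-4-benzyl-3-propanoyl-1,3-oxazolidin-2-one | CCC(=O)N1[C@H](Cc2ccccc2)COC1=O | starting material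
15 | (4R)-4-benzyl-3-{(2R,3R)-3-[(3S,4S,5R)-5-(3-chloropropyl)-4-ethenyl-3-ethyl-2-methoxyoxolan-2-yl]-3-hydroxy-2-methylpropanoyl}-1,3-oxazolidin-2-one | CC[C@H]1[C@H](C=C)[C@@H](CCCCl)OC1(OC)[C@H](O)[C@@H](C)C(=O)N2[C@H](Cc3ccccc3)COC2=O | intermediate
16 | (2R,3R)-3-[(3S,4S,5R)-5-(3-chloropropyl)-4-ethenyl-3-ethyl-2-methoxyoxolan-2-yl]-3-hydroxy-2-methylpropanoic acid | CC[C@H]1[C@H](C=C)[C@@H](CCCCl)OC1(OC)[C@H](O)[C@@H](C)C(O)=O | intermediate
17 | (3R,4R,5R,7R,8S,9S)-7-(3-chloropropyl)-8-ethenyl-9-ethyl-4-hydroxy-3-methyl-1,6-dioxaspiro[4.4]nonan-2-one | CC[C@H]1[C@H](C=C)[C@@H](CCCCl)O[C@@]12OC(=O)[C@H](C)[C@H]2O | intermediate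
18 | (3R,4R,5R,7R,8S,9S)-7-(3-chloropropyl)-9-ethyl-4-hydroxy-3-methyl-2-oxo-1,6-dioxaspiro[4.4]nonane-8-carbaldehyde | CC[C@H]1[C@H](C=O)[C@@H](CCCCl)O[C@@]12OC(=O)[C@H](C)[C@H]2O | intermediate
19 | (R)-N-[(E)-Sp-methylidene]-2-methylpropane-2-sulfinamide | CC[C@H]1[C@H](/C=N/[S@](=O)C(C)(C)C)[C@@H](CCCCl)O[C@@]12OC(=O)[C@H](C)[C@H]2O | intermediate
20 | (R)-N-[(1S)-1-Sp-but-3-yn-1-yl]-2-methylpropane-2-sulfinamide | CC[C@H]1[C@H]([C@H](CC#C)N[S@](=O)C(C)(C)C)[C@@H](CCCCl)O[C@@]12OC(=O)[C@H](C)[C@H]2O | intermediate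
21 | tert-butyl (3S)-4-[(4R)-4-benzyl-2-oxo-1,3-oxazolidin-3-yl]-3-methyl-4-oxobutanoate | CC(C)(C)OC(=O)C[C@H](C)C(=O)N1[C@H](Cc2ccccc2)COC1=O | intermediate
22 | (3S)-4-[(4R)-4-benzyl-2-oxo-1,3-oxazolidin-3-yl]-3-methyl-4-oxobutanoic acid | OC(=O)C[C@H](C)C(=O)N1[C@H](Cc2ccccc2)COC1=O | intermediate
23 | (3S)-4-[(4R)-4-benzyl-2-oxo-1,3-oxazolidin-3-yl]-3-methyl-4-oxobutanoyl chloride | ClC(=O)C[C@H](C)C(=O)N1[C@H](Cc2ccccc2)COC1=O | intermediate
24 | (R)-N-[(1S,7S)-8-[(4R)-4-benzyl-2-oxo-1,3-oxazolidin-3-yl]-7-methyl-5,8-dioxo-1-Sp-oct-3-yn-1-yl]-2-methylpropane-2-sulfinamide | CC[C@H]1[C@H]([C@H](CC#CC(=O)C[C@H](C)C(=O)N2[C@H](Cc3ccccc3)COC2=O)N[S@](=O)C(C)(C)C)[C@@H](CCCCl)O[C@@]14OC(=O)[C@H](C)[C@H]4O | intermediate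
25 | (R)-N-[(1S,5S,7S)-8-[(4R)-4-benzyl-2-oxo-1,3-oxazolidin-3-yl]-5-hydroxy-7-methyl-8-oxo-1-Sp-oct-3-yn-1-yl]-2-methylpropane-2-sulfinamide | CC[C@H]1[C@H]([C@H](CC#C[C@@H](O)C[C@H](C)C(=O)N2[C@H](Cc3ccccc3)COC2=O)N[S@](=O)C(C)(C)C)[C@@H](CCCCl)O[C@@]14OC(=O)[C@H](C)[C@H]4O | intermediate
26 | (R)-N-{(1S)-4-[(2S,4S)-4-methyl-5-oxooxolan-2-yl]-1-Sp-but-3-yn-1-yl}-2-methylpropane-2-sulfinamide | CC[C@H]1[C@H]([C@H](CC#C[C@@H]2C[C@H](C)C(=O)O2)N[S@](=O)C(C)(C)C)[C@@H](CCCCl)O[C@@]13OC(=O)[C@H](C)[C@H]3O | intermediate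
27 | (1S)-4-[(2S,4S)-4-methyl-5-oxooxolan-2-yl]-1-Sp-but-3-yn-1-amine | CC[C@H]1[C@H]([C@H](CC#C[C@@H]2C[C@H](C)C(=O)O2)N)[C@@H](CCCCl)O[C@@]13OC(=O)[C@H](C)[C@H]3O | intermediate
28 | azepane secondary amine: nitrogen of 27 joined to the terminal carbon of the propyl chain (ring A), N–H, alkynyl lactone side chain on the S aminomethine carbon; stereocentres in SMILES order S, R, R, S, S, S, R, R, R | CC[C@H]1[C@H]2[C@@H](CCCN[C@H]2CC#C[C@@H]3C[C@H](C)C(=O)O3)O[C@@]12OC(=O)[C@H](C)[C@H]2O | intermediate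
29 | CNP0272443.1: rings A and B as a 2-pyrroline fused through nitrogen to the azepane, ring E (2S,4S)-4-methyl-5-oxooxolan-2-yl on the enamine carbon, ring C oxolane with ethyl, ring D spiro hydroxy methyl lactone; stereocentres in SMILES order S, R, R, S, S, S, R, R, R | CC[C@H]1[C@H]2[C@@H](CCCN3C([C@@H]4C[C@H](C)C(=O)O4)=CC[C@@H]23)O[C@@]12OC(=O)[C@H](C)[C@H]2O | target

**Step count and risks**

Total step count: 19. Longest linear sequence: 17 steps (steps 1 to 13, then 16 to 19, from compound 1); the side branch from 14 is steps 14 and 15.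

The three steps most likely to fail:

Step 19 (the new step). The basic amine may deactivate the gold catalyst, or the enamine may tautomerize and erode the lactone-bearing centre. The fallback uses known reactions and reverses the order of ring closure. It sets out from the primary amine 27, isolated as the free base after the HCl stage of step 18. AgOTf (10 mol%) in MeCN at rt gives the 1-pyrroline (3S,5S)-3-methyl-5-[(2S)-2-Sp-3,4-dihydro-2H-pyrrol-5-yl]oxolan-2-one F5, by the established 5-endo-dig cyclization of a primary homopropargylic amine. NaI and i-Pr2NEt in MeCN at 70 °C then alkylate the imine nitrogen with the chloropropyl chain to the bicyclic iminium iodide F6. This loses a proton from the adjacent ring B methylene and gives 29 directly, so the route is rejoined at the target.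

Step 18. Closure of the seven-membered ring by the free amine may be slow or give oligomers. The fallback sets out from 27. 2-Nitrobenzenesulfonyl chloride and Et3N in CH2Cl2 give the sulfonamide N-{(1S)-4-[(2S,4S)-4-methyl-5-oxooxolan-2-yl]-1-Sp-but-3-yn-1-yl}-2-nitrobenzenesulfonamide F3. K2CO3 and NaI in DMF at 60 °C close ring A by alkylation of the acidic sulfonamide nitrogen to the N-(2-nitrophenylsulfonyl)azepane F4. PhSH and K2CO3 in MeCN remove the sulfonyl group and return to 28.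

Step 6. Methylenation of the hindered lactone may stall, or enol ether 10 may isomerize into the ring. The fallback sets out from 9. 2-Lithio-1,3-dithiane (1,3-dithiane, n-BuLi, THF, −78 °C) adds once to the lactone carbonyl to give the hemiketal (3S,4S,5R)-5-(3-chloropropyl)-2-(1,3-dithian-2-yl)-4-ethenyl-3-ethyloxolan-2-ol F1. CSA in MeOH at rt gives the methyl ketal 2-[(3S,4S,5R)-5-(3-chloropropyl)-4-ethenyl-3-ethyl-2-methoxyoxolan-2-yl]-1,3-dithiane F2. MeI and CaCO3 in MeCN/H2O at 40 °C hydrolyse the dithiane and return to aldehyde 13, bypassing 10 to 12.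

Further compounds
F1 | step 6 | (3S,4S,5R)-5-(3-chloropropyl)-2-(1,3-dithian-2-yl)-4-ethenyl-3-ethyloxolan-2-ol | CC[C@H]1[C@H](C=C)[C@@H](CCCCl)OC1(O)C1SCCCS1
F2 | step 6 | 2-[(3S,4S,5R)-5-(3-chloropropyl)-4-ethenyl-3-ethyl-2-methoxyoxolan-2-yl]-1,3-dithiane | CC[C@H]1[C@H](C=C)[C@@H](CCCCl)OC1(OC)C1SCCCS1
F3 | step 18 | N-{(1S)-4-[(2S,4S)-4-methyl-5-oxooxolan-2-yl]-1-Sp-but-3-yn-1-yl}-2-nitrobenzenesulfonamide | CC[C@H]1[C@H]([C@H](CC#C[C@@H]2C[C@H](C)C(=O)O2)NS(=O)(=O)c2ccccc2[N+](=O)[O-])[C@@H](CCCCl)O[C@@]13OC(=O)[C@H](C)[C@H]3O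
F4 | step 18 | N-(2-nitrophenylsulfonyl) derivative of azepane 28 | CC[C@H]1[C@H]2[C@@H](CCCN([C@H]2CC#C[C@@H]3C[C@H](C)C(=O)O3)S(=O)(=O)c3ccccc3[N+](=O)[O-])O[C@@]12OC(=O)[C@H](C)[C@H]2O
F5 | step 19 | (3S,5S)-3-methyl-5-[(2S)-2-Sp-3,4-dihydro-2H-pyrrol-5-yl]oxolan-2-one | CC[C@H]1[C@H]([C@@H]2CCC(=N2)[C@@H]2C[C@H](C)C(=O)O2)[C@@H](CCCCl)O[C@@]13OC(=O)[C@H](C)[C@H]3O
F6 | step 19 | bicyclic iminium iodide formed by N-alkylation of F5 with its chloropropyl chain | CC[C@H]1[C@H]2[C@@H](CCC[N+]3=C([C@@H]4C[C@H](C)C(=O)O4)CC[C@@H]23)O[C@@]12OC(=O)[C@H](C)[C@H]2O.[I-]
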